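The number to hold on to is 0.339, the rise exponent n: the power of time t by which the rate of making product climbs in the delta run while product P builds up.

1. apparent order in free catalyst when 30% of the starting material are converted (percent change of the rate of making product for one percent more free catalyst charged)

- delta: starting material 31 mM; partner 62 mM; free catalyst 4.6 mM; the very flask that is asked about, followed so far
- flask: starting material 31 mM; partner 62.0 mM; free catalyst 4.6 mM

delta run (percent of the starting material charged)

| time / min | product / % | starting material / % |
|---|---|---|
| 15.0 | 5.7 | 61.6 |
| 40.0 | 21.2 | 31.5 |
| 80.0 | 36.6 | 13.7 |
| 120 | 46.4 | 8.7 |

(scatter of a reading: 0.3 percentage points)

- what has gone from starting material into another species counts as reacted, even if it can come back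
- no earlier run changes the charge of free catalyst; that part of a forecast is a guess

Delta is the very flask asked about, followed so far, with the same charges of free catalyst and partner, so its readings are this flask's own. Partner stands at twice the starting material, so if one partner goes into each product, starting material is the limiting reagent in this flask. I read the rise on logarithms, from the first two product readings of the delta run, each with its scatter of 0.3 percentage points:

n = log(21.2%/5.7%) / log(40.0 min/15.0 min) − 1

Taking the loss of starting material as first order up to its first reading, this flask reaches 30% conversion near 11.0 min, earlier than that first reading, so I am extrapolating n backwards. I assume that one percent more free catalyst lifts the rate at a given time by one percent and brings the same conversion one percent sooner, which costs n percent on the rising curve: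

order = 1 − n = 0.661

The forecast gives 0.85, higher than my figure: “If catalyst drives the product-forming step, the order is near 1”.

The flask gives 0.69, with 30% conversion reached at 10.5 min.

    starting material + free catalyst → catalyst intermediate A (k = 0.0920 /M/s)
    partner + catalyst intermediate A → catalyst intermediate B (k = 0.0360 /M/s)
    catalyst intermediate B → catalyst intermediate C (k = 0.00320 /s)
    catalyst intermediate C → free catalyst + product (k = 0.0330 /s)
    starting material ⇌ dormant form (K = 2.90, k = 3.50 × 10⁻⁴ /s)

Carried from that moment to 41.92 min, n would raise the rate by a factor of 1.60, but at 70 percent conversion, reached at that time, the flask's rate stands at 0.83 of its value at 30% conversion.

The numbers in the tables are calculated for substances that don't exist, noise included.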